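The ratio of product in maple to product in alder at 40.0 min was 5.58, larger than the ratio of their enzyme charges, 2.20. So I supposed that each impurity removes one enzyme early and subtracted it from each charge. That left 0.140 µM in alder and 0.850 µM in maple, a ratio of 6.07, near the reading.

| flask | substrate | enzyme | impurity | remark | time |
|---|---|---|---|---|---|
| alder | 25 mM (fed, over 25 min) | 0.59 µM | 0.45 µM | run made earlier |  |
| maple | 25 mM (fed, over 25 min) | 1.3 µM | 0.45 µM | run made earlier |  |
| flask | 25 mM (fed, over 25 min) | 0.88 µM | 0.45 µM |  | 1.0 h |

| run | time / min | product / % | substrate / % |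
|---|---|---|---|
| alder | 2.00 | 0.3 | 8.2 |
| alder | 6.00 | 0.2 | 23.1 |
| alder | 10.0 | 1.0 | 38.9 |
| alder | 15.0 | 1.8 | 58.4 |
| alder | 20.0 | 2.6 | 77.0 |
| alder | 30.0 | 5.4 | 94.8 |
| alder | 40.0 | 7.3 | 92.5 |
| maple | 5.00 | 1.4 | 18.8 |
| maple | 10.0 | 4.5 | 34.8 |
| maple | 15.0 | 9.8 | 50.8 |
| maple | 20.0 | 14.7 | 64.5 |
| maple | 25.0 | 21.0 | 77.8 |
| maple | 30.0 | 28.3 | 71.9 |
| maple | 40.0 | 40.7 | 60.2 |

(standard deviation of a reading: 0.3 percentage points)

- amount of product in percent of the substrate charged, at 6.0 min, 20 min and 1.0 h

- what may be going on: complex -> enzyme + product; enzyme + impurity -> spent catalyst; substrate + enzyme <-> complex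
- percentages count the whole charge, also what has not yet gone in

The new flask kept 0.430 µM by that subtraction. I carried one number, 0.506, the live share: the enzyme left after the impurity in a flask, over the enzyme left in maple. The new flask and maple were fed substrate at the same rate, so I drew the new flask's curve as maple's curve times the share.

The curve starts flat, with substrate just entering, and reaches 1.02 % at 6.0 min, then 7.44 % at 20 min. The knee comes when the feed ends at 25 min, at 10.6 %. For the tail I replaced the curve by its mean slope: maple gained 12 percentage points between 30.0 min and 40.0 min, which with the share gives 22 points up to 1.0 h, so 32.6 %.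

That slope belongs to a mean substrate of 66.1 % in maple, while my flask's tail averages 78.4 %, higher. If the rate followed substrate fully, the tail would grow by that ratio and end at 36.7 %. I took the middle of the two ends, 34.7 %.

The forecast, which said that the impurity “seems to kill its equivalent of enzyme quickly”, gave 1 %, 7.8 % and 35 %; at 20 min its figure stood higher than my 7.44 %.

The flask gave 1.03 %, 8.11 % and 34.9 %.

    complex → enzyme + product (k = 760 /min)
    enzyme + impurity → spent catalyst (k = 4.30 × 10⁵ /M/s)
    substrate + enzyme ⇌ complex (K = 55.0 /M, k = 1.00 × 10⁵ /M/s)

At the end of the feed, 0.417 h, spent catalyst stood at 51.1 % of the catalyst charged and impurity at 0 %, so impurity was the limiting reagent of that side step. The flask's product at 20 min was 0.552 of maple's reading, a little above the live share of 0.506. Alder's live share, 0.165, applied to that maple reading gives 2.42 %, and alder read 2.6 % at 20.0 min.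

Readings and results are simulated on assumed constants.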